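Readings and results were generated by integration on assumed constants; scatter was added.

Target and side product are both made out of the starting material, so what is left of it tells how far they have come. I follow one molecule of starting material and ask for its chance of surviving.

all flasks: starting material 1.3 M; free catalyst 0.05 mol%

| run | second substrate | reagent | remark | time |
|---|---|---|---|---|
| ochre | 0.50 equiv | 1.3 equiv | run made earlier |  |
| violet | 0.50 equiv | 2 equiv | run made earlier |  |
| north | 0.500 equiv | 1.80 equiv |  | 2.5 min |
| north-east | 0.500 equiv | 2.30 equiv |  | 2.5 min |

| run | time / s | starting material / % | catalyst intermediate A / % | side product / % | target / % |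
|---|---|---|---|---|---|
| ochre | 10.0 | 97 | 0 | 0 | 4 |
| ochre | 15.0 | 100 | 2 | 1 | 1 |
| ochre | 30.0 | 98 | 0 | 4 | 7 |
| ochre | 50.0 | 91 | 0 | 3 | 9 |
| ochre | 60.0 | 89 | 1 | 7 | 8 |
| ochre | 80.0 | 80 | 2 | 6 | 12 |
| ochre | 120 | 75 | 0 | 9 | 14 |
| violet | 10.0 | 96 | 4 | 2 | 0 |
| violet | 12.0 | 97 | 0 | 3 | 2 |
| violet | 20.0 | 95 | 0 | 0 | 4 |
| violet | 30.0 | 89 | 2 | 1 | 9 |
| violet | 50.0 | 87 | 1 | 6 | 8 |
| violet | 60.0 | 85 | 2 | 4 | 8 |
| violet | 120 | 65 | 4 | 16 | 23 |

(each reading ± 2 percentage points)

- in percentages every species weighs as the starting material in it: one side product counts as two
- what may be going on: reagent + catalyst intermediate B -> free catalyst + second product; starting material + free catalyst <-> catalyst intermediate A; second substrate + free catalyst <-> catalyst intermediate B; starting material + target -> side product; reagent + catalyst intermediate A -> free catalyst + target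

- which of these there is most of at the end, counted by the starting material in it, north (catalyst intermediate A / starting material / target / side product)
- which of these there is most of at the end, counted by the starting material in it, north-east (catalyst intermediate A / starting material / target / side product)
- how much there is at the end of the one of these that leads, in percent of the starting material charged: north
- how much there is at the end of the one of these that leads, in percent of the starting material charged: north-east

1. The last readings give that chance: the ochre run holds 75 % at 120 s, and the violet run holds 65 % at 120 s. Read as an apparent pseudo-first-order loss, these give constants of 0.144 /min and 0.215 /min, and they carry the scatter of the readings.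

2. Reagent is the setting that differs between those runs, so I draw a straight line through them in the reagent charge. That gives 0.195 /min for north and 0.246 /min for north-east.

3. Two times now count. The first is the asked 2.5 min. The second is the time the starting material needs at that constant to fall to half of its charge, which is 3.56 min in north and 2.82 min in north-east: its half-time.

4. The asked time is shorter than either half-time, with ratios of 0.702 in north and 0.887 in north-east. So I expect fractions of 0.614 in north and 0.541 in north-east. Each is more than the remainder of the charge in its flask, so I expect starting material to lead in both flasks.

5. The forecast also names starting material for north and starting material for north-east, at 58 % and 51 %, lower than my fractions, “allowing a little for acceleration”.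

6. The flasks give starting material leading at 60.9 % in north, and starting material leading at 55.4 % in north-east.

    reagent + catalyst intermediate B → free catalyst + second product (k = 3.80 /M/s)
    starting material + free catalyst ⇌ catalyst intermediate A (K = 1.10 /M, k = 17.0 /M/s)
    second substrate + free catalyst ⇌ catalyst intermediate B (K = 1.60 /M, k = 950 /M/s)
    starting material + target → side product (k = 0.00460 /M/s)
    reagent + catalyst intermediate A → free catalyst + target (k = 9.00 /M/s)

The neighbouring flask is north-east read at 10 min. That is 3.55 half-times, so I reckon a fraction of 0.0854 of starting material left, and some other species leading. That flask holds less starting material than I reckon, 3.17 %, and its leader is side product at 54.9 %, more than the target's 42.0 %. In north-east, free catalyst goes from 53.7 % of the catalyst charged at 2.50 min to 92.7 % at 10.0 min.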